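The oxolane is numbered O1, C2 (aryl cis to the arm C3a on C3), C3, C4 (arm C4a), C5 (aryl trans to C4a); the target is the (2R,3R,4R,5S) isomer.
Retrosynthesis: both arm hydroxyls are masked as acetates, then C2–O1, C5–O1 and C3–C4 are cut at once. This leaves water and two molecules of sinapyl acetate, which goes back through sinapyl alcohol and methyl sinapate to sinapic acid.
Enabling feature: C3–C4 links the side-chain β-carbons of two identical 4-hydroxy-3,5-dimethoxyphenyl-C3 halves and O1 spans their benzylic carbons C2 and C5. Each benzylic carbon lies para to a free phenol, so the oxolane ring is the hydrate of an 8–8' bis(quinone methide).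
Forward order: side-chain adjustment (ester, allylic alcohol, γ-acetate), then the oxolane, the only ring made, in one oxidative dimerisation, then deacetylation.
Stereochemistry: C3/C4 come from si–si pairing of two radicals in a (+)-pinoresinol-type dirigent protein. C2 and C5 come from allylic 1,3-strain in the two quinone methides (free water enters anti to the C4 branch, tethered O1 enters syn to C3).

Key step: step 4

Assumption: the dirigent protein is a recombinant (+)-pinoresinol-forming protein of the Forsythia intermedia type whose pocket has been widened by mutagenesis and screening for the second methoxy group and the acetoxy tail; it and the commercial Trametes versicolor laccase act catalytically and add no atoms.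

Step 1
Reactants: 1 sinapic acid
Product: 2 methyl sinapate, methyl (E)-3-(4-hydroxy-3,5-dimethoxyphenyl)prop-2-enoate
Conditions: MeOH, H2SO4 (cat.), reflux
Reagents that add atoms: methanol, CO
Why: Fischer esterification, in which the large excess of methanol drives the acid-catalysed equilibrium to the ester while the phenol and the E-alkene stay untouched.

Step 2
Reactants: 2 methyl sinapate
Product: 3 sinapyl alcohol, 4-[(E)-3-hydroxyprop-1-enyl]-2,6-dimethoxyphenol
Conditions: i-Bu2AlH (DIBAL-H, 4 equiv), toluene, 0 °C; then aq. KNaC4H4O6 (potassium sodium tartrate)
Reagents that add atoms: none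
Why: DIBAL-H 1,2-reduction of an α,β-unsaturated ester, well established for unprotected hydroxycinnamate esters: one equivalent is consumed by the phenol as aluminium phenoxide, two more take the ester through the aldehyde level to the allylic alkoxide without conjugate reduction, so the E-alkene is retained, and the non-acidic tartrate work-up spares the acid-sensitive product.

Step 3
Reactants: 3 sinapyl alcohol, 4 vinyl acetate
Product: 5 sinapyl acetate, (E)-3-(4-hydroxy-3,5-dimethoxyphenyl)prop-2-enyl acetate
Conditions: Candida antarctica lipase B (immobilised), vinyl acetate (5 equiv), MTBE/THF, 30 °C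
Reagents that add atoms: vinyl acetate (4), C=COC(C)=O
Why: Lipase-catalysed irreversible transesterification with an enol ester, in which the acyl-enzyme passes acetyl to the unhindered primary allylic hydroxyl, the phenol flanked by two methoxy groups is not accepted as nucleophile, and tautomerisation of the released enol prevents the back reaction.

Step 4
Reactants: 5 sinapyl acetate (two molecules)
Product: 9 (2R,3R,4R,5S)-3,4-bis(acetoxymethyl)-2,5-bis(4-hydroxy-3,5-dimethoxyphenyl)oxolane, via phenoxyl radical 6 (not isolated), via bis(quinone methide) 7 (not isolated), via hydroxy quinone methide 8 (not isolated)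
Conditions: laccase (Trametes versicolor, low activity), dirigent protein (sites in excess over the radical flux), O2 (air), MES/NaOH buffer pH 5.0–acetone 95:5, 25 °C, 5 fed over several hours; EtOAc extraction, SiO2 chromatography (removal of the other oxolane diastereomers)
Reagents that add atoms: water, O
Why: Proposed new method: laccase removes one electron and one proton from the phenol of each molecule of 5, two radicals 6 (spin density on the side-chain carbon next to CH2OAc) are held in the dirigent pocket and join si face to si face to form C3–C4 in the twofold-symmetric (R,R)-bis(quinone methide) 7, water adds to either of its equivalent methide carbons (C2–O1) to give 8, and the new benzylic hydroxyl adds to the remaining methide carbon (C5–O1) with rearomatisation. The closest known reaction types are the laccase or peroxidase dehydrodimerisation of γ-acylated sinapyl alcohols, which gives racemic 8–8' oxolanes by water capture, and the dirigent-protein-guided coupling of coniferyl alcohol radicals to (+)-pinoresinol; what has not been shown is a dirigent protein steering a 3,5-dimethoxylated, γ-acetylated radical. The one ring formed, the oxolane, closes 5-exo-trig, since O1 attacks C5 while the double bond from C5 to the six-membered ring stays outside the forming ring. C3 and C4 are set together by the protein, equal faces giving the trans arms and the pocket giving the (3R,4R) sense of the (+)-pinoresinol series; C2 follows from allylic 1,3-strain in 7, which turns H3 into the methide plane so that water enters opposite the branched C4 substituent, on the side of the slim CH2OAc arm, and this ends as aryl cis to C3a once the ring is closed; C5 follows from the same strain in 8, where O1 hangs on C3 and can only reach the methide face turned towards C3, which leaves the C5 aryl trans to C4a. The step needs 8–8' regioselectivity and oxolane instead of furofuran closure, and the substrate secures both, because methoxy groups occupy both ring positions ortho to the phenoxyl oxygen and both primary hydroxyls are acetylated, so that 8–O–4' coupling is the only rival and is kept down by the low radical flux. Further oxidation of the phenolic product is limited by the slow feed of 5 and by stopping at its consumption, and the acetates are stable at pH 5.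

Step 5
Reactants: 9 (2R,3R,4R,5S)-oxolane diacetate
Product: 10 [(2R,3R,4R,5S)-2,5-bis(4-hydroxy-3,5-dimethoxyphenyl)oxolane-3,4-diyl]dimethanol (target)
Conditions: K2CO3 (0.3 equiv), MeOH, argon, 0 °C to rt; then NaH2PO4/Na2HPO4 buffer pH 7
Reagents that add atoms: none
Why: Zemplén-type transesterification, in which catalytic methoxide from K2CO3 in methanol cleaves the two primary acetates, no bond at C2–C5 is touched at or below room temperature, exclusion of air protects the electron-rich phenolates, and the neutral quench avoids acid-induced benzylic epimerisation.

Compound list
1 | sinapic acid, (E)-3-(4-hydroxy-3,5-dimethoxyphenyl)prop-2-enoic acid | COc1cc(/C=C/C(=O)O)cc(OC)c1O | starting material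
2 | methyl sinapate | COc1cc(/C=C/C(=O)OC)cc(OC)c1O | intermediate
3 | sinapyl alcohol | COc1cc(/C=C/CO)cc(OC)c1O | intermediate
4 | vinyl acetate | C=COC(C)=O | starting material
5 | sinapyl acetate | COc1cc(/C=C/COC(C)=O)cc(OC)c1O | intermediate
6 | sinapyl acetate phenoxyl radical | COc1cc(/C=C/COC(C)=O)cc(OC)c1[O] | intermediate
7 | (2R,3R)-2,3-bis[(3,5-dimethoxy-4-oxocyclohexa-2,5-dien-1-ylidene)methyl]butane-1,4-diyl diacetate | COC1=CC(=C[C@@H](COC(C)=O)[C@H](COC(C)=O)C=C2C=C(OC)C(=O)C(OC)=C2)C=C(OC)C1=O | intermediate
8 | (2R,3R)-2-[(R)-hydroxy(4-hydroxy-3,5-dimethoxyphenyl)methyl]-3-[(3,5-dimethoxy-4-oxocyclohexa-2,5-dien-1-ylidene)methyl]butane-1,4-diyl diacetate | COc1cc([C@H](O)[C@@H](COC(C)=O)[C@H](COC(C)=O)C=C2C=C(OC)C(=O)C(OC)=C2)cc(OC)c1O | intermediate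
9 | (2R,3R,4R,5S)-3,4-bis(acetoxymethyl)-2,5-bis(4-hydroxy-3,5-dimethoxyphenyl)oxolane | COc1cc([C@H]2O[C@@H](c3cc(OC)c(O)c(OC)c3)[C@@H](COC(C)=O)[C@@H]2COC(C)=O)cc(OC)c1O | intermediate
10 | [(2R,3R,4R,5S)-2,5-bis(4-hydroxy-3,5-dimethoxyphenyl)oxolane-3,4-diyl]dimethanol | COc1cc([C@H]2O[C@@H](c3cc(OC)c(O)c(OC)c3)[C@@H](CO)[C@@H]2CO)cc(OC)c1O | target

Total step count: 5. Longest linear sequence: 5 steps (1 → 2 → 3 → 5 → 9 → 10).

Steps most likely to fail

Step 4. Several processes would erode enantiomeric purity, diastereoselectivity and mass balance:
- coupling of radicals that never enter the pocket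
- refusal of the widened pocket to bind the acetylated syringyl radical
- a weak facial bias in the water capture at C2
- further oxidation of the phenolic product

The fallback uses known chemistry and takes the absolute configuration from resolution instead of from a template. Setting out from 5, the dehydrodimerisation is run with laccase and O2 alone in buffer/acetone, the reaction type established for γ-acylated sinapyl alcohols. Silica gel chromatography should then deliver the cis,trans,trans diastereomer as the racemate, that is 9 together with its mirror image, the (2S,3S,4S,5R)-diacetate F1. Preparative HPLC on an amylose tris(3,5-dimethylphenylcarbamate) phase separates the two, and the enantiomers are assigned by circular dichroism against computed spectra. The route is rejoined at 9.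

Step 5. Phenolate-assisted opening of a benzylic C–O bond (epimerisation at C2 towards the all-trans arrangement) and air oxidation of the phenolates could degrade the product during base treatment. The fallback masks the phenols so that no quinone methide can form while the esters are cleaved. Setting out from 9, TBSCl and imidazole in DMF should give the bis(tert-butyldimethylsilyl ether) diacetate F2. i-Bu2AlH in CH2Cl2 at −78 °C removes both acetates reductively to give the bis(silyl ether) diol F3. Bu4NF buffered with AcOH in THF at 0 °C then frees the phenols, and the route is rejoined at 10.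

Step 3. Sluggish acyl transfer to the poorly soluble substrate, incomplete discrimination between the two hydroxyl types, or ionisation of the allylic acetate during purification could spoil the supply of monomer. The fallback replaces selective acylation by selective deacylation. Setting out from 3, Ac2O in pyridine acetylates both hydroxyls to give 4-O-acetylsinapyl acetate F4. One equivalent of pyrrolidine in CH2Cl2 at 0 °C cleaves only the aryl acetate by aminolysis, and the route is rejoined at 5.

Further compounds
F1 | step 4 | (2S,3S,4S,5R)-3,4-bis(acetoxymethyl)-2,5-bis(4-hydroxy-3,5-dimethoxyphenyl)oxolane (mirror image of 9) | COc1cc([C@@H]2O[C@H](c3cc(OC)c(O)c(OC)c3)[C@H](COC(C)=O)[C@H]2COC(C)=O)cc(OC)c1O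
F2 | step 5 | (2R,3R,4R,5S)-3,4-bis(acetoxymethyl)-2,5-bis[4-(tert-butyldimethylsilyloxy)-3,5-dimethoxyphenyl]oxolane | COc1cc([C@H]2O[C@@H](c3cc(OC)c(O[Si](C)(C)C(C)(C)C)c(OC)c3)[C@@H](COC(C)=O)[C@@H]2COC(C)=O)cc(OC)c1O[Si](C)(C)C(C)(C)C
F3 | step 5 | [(2R,3R,4R,5S)-2,5-bis[4-(tert-butyldimethylsilyloxy)-3,5-dimethoxyphenyl]oxolane-3,4-diyl]dimethanol | COc1cc([C@H]2O[C@@H](c3cc(OC)c(O[Si](C)(C)C(C)(C)C)c(OC)c3)[C@@H](CO)[C@@H]2CO)cc(OC)c1O[Si](C)(C)C(C)(C)C
F4 | step 3 | 4-O-acetylsinapyl acetate, (E)-3-(4-acetoxy-3,5-dimethoxyphenyl)prop-2-enyl acetate | COc1cc(/C=C/COC(C)=O)cc(OC)c1OC(C)=O
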